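**Retrosynthetic overview**
1. The target is 1-oxacyclotritriacontan-2-one, the 33-membered lactone of 32-hydroxydotriacontanoic acid (C32H62O2; C1 = lactone C=O, C2–C31 = CH2, C32 = O–CH2; achiral).
2. The key disconnection is C31–C32. C32 is introduced as an electrophilic chloromethyl carbon and C31 as an alkene terminus, so the two are joined through a radical: the acyloxymethyl radical at C32, released from an S-(acyloxymethyl) xanthate, adds 33-endo to the terminal vinyl group C30=C31 of its own acyl chain, and the xanthate group transfers to C30. The xanthate is then reduced off.
3. Enabling feature: the ring oxygen O1 bonded directly to C32 (its lone pair stabilises the C32 radical, and the O–CH2–S unit is made from the carboxylate and a one-carbon dielectrophile), the unbranched C30–C31 segment that can be carried as a vinyl group, and the strain-free 33-membered ring. This is the only ring, formed in step 5.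
4. The precursor acid, hentriacont-30-enoic acid, is assembled C11 + C10 + C10 from 11-bromoundec-1-ene, 1,10-dibromodecane and 10-bromodecanoic acid by two Cu-catalysed Grignard/alkyl bromide couplings.

Key step: step 5

Remark: the target has no stereocentre; the single stereocentre that appears on the way (C30 of compound 11) is racemic and is removed in step 6.

**Route**

Step 1
Reactants: 1 11-bromoundec-1-ene; 2 1,10-dibromodecane (3 eq)
Product: 4 21-bromohenicos-1-ene, via undec-10-enylmagnesium bromide 3 (not isolated)
Conditions: Mg, THF, 40 °C; then 2 (3 eq), Li2CuCl4 (3 mol%), THF, −10 °C → rt; excess 2 recovered by distillation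
Reagents that add atoms: none
Why: Cu-catalysed Grignard/alkyl bromide cross-coupling (Kochi-type sp3–sp3 coupling) is reliable for primary partners and leaves the terminal alkene untouched, and the excess of the symmetrical dibromide should hold coupling at both ends down.

Step 2
Reactants: 4 21-bromohenicos-1-ene; 5 10-bromodecanoic acid
Product: 8 hentriacont-30-enoic acid, via henicos-20-enylmagnesium bromide 6 (not isolated), via chloromagnesium 10-bromodecanoate 7 (not isolated)
Conditions: 4, Mg, THF, 45 °C; 5, MeMgCl (1.0 eq), THF, −20 °C; then both, Li2CuCl4 (5 mol%), THF, −20 °C → rt; aq. HCl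
Reagents that add atoms: none
Why: the same Kochi-type Cu-catalysed coupling is standard with ω-bromoalkanoic acids once the acid is masked as its halomagnesium carboxylate, which is inert to the Grignard reagent at low temperature, so the C31 acid should be reached without protecting groups.

Step 3
Reactants: 8 hentriacont-30-enoic acid
Product: 9 chloromethyl hentriacont-30-enoate
Conditions: ClCH2OSO2Cl (1.2 eq), NaHCO3 (4 eq), Bu4NHSO4 (0.1 eq), CH2Cl2/H2O, rt → 35 °C
Reagents that add atoms: chloromethyl chlorosulfate, ClCOS(=O)(=O)Cl
Why: phase-transfer O-alkylation of a carboxylate with chloromethyl chlorosulfate is the standard preparation of chloromethyl esters; the chlorosulfate is displaced in preference to chloride and the alkene is inert.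

Step 4
Reactants: 9 chloromethyl hentriacont-30-enoate
Product: 10 [(ethoxycarbonothioyl)sulfanyl]methyl hentriacont-30-enoate
Conditions: KSC(S)OEt (1.2 eq), acetone/THF, 0 °C → rt
Reagents that add atoms: potassium O-ethyl xanthate, CCOC(=S)[S-].[K+]
Why: SN2 displacement of the oxygen-activated chloride by the soft xanthate sulfur, the usual entry to S-alkyl dithiocarbonates for radical group transfer.

Step 5
Reactants: 10 [(ethoxycarbonothioyl)sulfanyl]methyl hentriacont-30-enoate
Product: 11 31-[(ethoxycarbonothioyl)sulfanyl]-1-oxacyclotritriacontan-2-one (racemic)
Conditions: dilauroyl peroxide (0.1 eq portions until conversion), degassed ClCH2CH2Cl, 2 mM, reflux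
Reagents that add atoms: none
Why: Proposed new method: undecyl radicals from dilauroyl peroxide add to the C=S group of 10 and expel the acyloxymethyl radical RC(=O)O–CH2• (C32), which is stabilised by the lone pair of the adjacent ester oxygen and, being stored reversibly as dormant dithiocarbonate with no hydrogen donor present, should persist until it adds to the unsubstituted terminus (C31) of the vinyl group; the secondary C30 radical then takes the dithiocarbonate group from a further molecule of 10 and propagates the chain (degenerative xanthate group transfer). The closest known reaction types are the intermolecular xanthate-transfer addition of heteroatom-stabilised radicals (imidomethyl, α-acyloxyalkyl) to unactivated terminal alkenes and atom-transfer radical macrolactonisation of ω-alkenyl haloacetates; new here is closure of a macrolactone at its O–CH2/CH2 bond by an acyloxymethyl radical. The single ring closes in the 33-endo-trig mode, which for a monosubstituted alkene is the normal anti-Markovnikov sense of radical addition, and the strain-free 33-membered ring imposes no transannular penalty. The only new stereocentre, C30 bearing the dithiocarbonate, forms without control as a racemate and is deleted in step 6. The selectivity needed is ring closure over intermolecular addition and over premature reduction: the first is secured by the 2 mM dilution, the second by the transfer mechanism itself, and the terminal alkene is the only radical acceptor in the molecule, so no regiochemical alternative exists.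

Step 6
Reactants: 11 31-[(ethoxycarbonothioyl)sulfanyl]-1-oxacyclotritriacontan-2-one
Product: 12 1-oxacyclotritriacontan-2-one
Conditions: (Me3Si)3SiH (1.5 eq), AIBN (0.2 eq), toluene, 85 °C
Reagents that add atoms: none
Why: radical-chain reduction of a secondary S-alkyl dithiocarbonate (Barton–McCombie-type C–S cleavage with tris(trimethylsilyl)silane) should replace the xanthate by hydrogen, which removes the only stereocentre and leaves the lactone untouched.

**Compound list**
1 | 11-bromoundec-1-ene | C=CCCCCCCCCCBr | starting material
2 | 1,10-dibromodecane | BrCCCCCCCCCCBr | starting material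
3 | undec-10-enylmagnesium bromide | C=CCCCCCCCCC[Mg]Br | intermediate
4 | 21-bromohenicos-1-ene | C=CCCCCCCCCCCCCCCCCCCCBr | intermediate
5 | 10-bromodecanoic acid | OC(=O)CCCCCCCCCBr | starting material
6 | henicos-20-enylmagnesium bromide | C=CCCCCCCCCCCCCCCCCCCC[Mg]Br | intermediate
7 | chloromagnesium 10-bromodecanoate | BrCCCCCCCCCC(=O)O[Mg]Cl | intermediate
8 | hentriacont-30-enoic acid | OC(=O)CCCCCCCCCCCCCCCCCCCCCCCCCCCCC=C | intermediate
9 | chloromethyl hentriacont-30-enoate | ClCOC(=O)CCCCCCCCCCCCCCCCCCCCCCCCCCCCC=C | intermediate
10 | [(ethoxycarbonothioyl)sulfanyl]methyl hentriacont-30-enoate | CCOC(=S)SCOC(=O)CCCCCCCCCCCCCCCCCCCCCCCCCCCCC=C | intermediate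
11 | 31-[(ethoxycarbonothioyl)sulfanyl]-1-oxacyclotritriacontan-2-one (racemic) | O=C1CCCCCCCCCCCCCCCCCCCCCCCCCCCCC(SC(=S)OCC)CCO1 | intermediate
12 | 1-oxacyclotritriacontan-2-one | O=C1CCCCCCCCCCCCCCCCCCCCCCCCCCCCCCCO1 | target

**Count and risks**
Total steps: 6. Longest linear sequence: 6 steps (1 → 4 → 8 → 9 → 10 → 11 → 12).

Steps most likely to fail:

Step 5 (proposed new method). At the dilution needed for a 33-membered ring the transfer chain may become too short, so that conversion stalls, or intermolecular addition may lead to oligomers. The fallback uses known chemistry and closes the ring one bond further along (C30=C31). It sets out from acid 8, which is esterified with allyl alcohol (DCC, DMAP, CH2Cl2) to allyl hentriacont-30-enoate F1. Ring-closing metathesis (second-generation Ru benzylidene catalyst, 1,4-benzoquinone, CH2Cl2, 1 mM, reflux) should give 1-oxacyclotritriacont-31-en-2-one F2 as an E/Z mixture. Hydrogenation (H2, Pd/C, EtOAc) returns to the route at 12.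

Step 2. Formation of the waxy C21 Grignard reagent may be sluggish, it may homocouple (Wurtz-type), and the carboxylate salt may precipitate at low temperature, so that the cross-coupling is starved. The fallback sets out from bromide 4 and replaces the Grignard coupling by an alkyl–alkyl Suzuki–Miyaura coupling. Commercial methyl dec-9-enoate is hydroborated with 9-BBN (1.0 eq, THF, rt) to methyl 10-(9-borabicyclo[3.3.1]nonan-9-yl)decanoate F3. Coupling of F3 with 4 (Pd(OAc)2, PCy3, K3PO4·H2O, THF, rt) should give methyl hentriacont-30-enoate F4. Saponification (LiOH, THF/MeOH/H2O, then acid) returns to the route at 8.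

Step 1. Coupling at both ends of the symmetrical dibromide and homocoupling of the Grignard reagent may erode mono-selectivity and give hydrocarbon mixtures that are hard to separate. The fallback sets out from 1 (as its Grignard reagent 3) and uses an electrophile with differentiated ends. Commercial 10-bromodecan-1-ol is deprotonated with MeMgCl (THF, −20 °C) to chloromagnesium 10-bromodecan-1-olate F5, which is coupled with 3 (Li2CuCl4, THF, −10 °C → rt) to henicos-20-en-1-ol F6. Appel bromination (CBr4, PPh3, CH2Cl2, 0 °C) returns to the route at 4.

Further compounds
F1 | step 5 | allyl hentriacont-30-enoate | C=CCOC(=O)CCCCCCCCCCCCCCCCCCCCCCCCCCCCC=C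
F2 | step 5 | 1-oxacyclotritriacont-31-en-2-one (E/Z mixture) | O=C1CCCCCCCCCCCCCCCCCCCCCCCCCCCCC=CCO1
F3 | step 2 | methyl 10-(9-borabicyclo[3.3.1]nonan-9-yl)decanoate | COC(=O)CCCCCCCCCB1C2CCCC1CCC2
F4 | step 2 | methyl hentriacont-30-enoate | COC(=O)CCCCCCCCCCCCCCCCCCCCCCCCCCCCC=C
F5 | step 1 | chloromagnesium 10-bromodecan-1-olate | BrCCCCCCCCCCO[Mg]Cl
F6 | step 1 | henicos-20-en-1-ol | C=CCCCCCCCCCCCCCCCCCCCO
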